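Ring A is disconnected at two neighbouring bonds, C1–C(=O) and C2–O, so that the ring-B acid is inserted whole into a C1≡C2 aryne. The feature exploited is that the aroyl-bearing C1 and the hydroxylated C2 of ring A are ortho, while the oxygen on C6 flanks C1 and polarises the aryne so that oxygen enters at C2 and acyl at C1. One operation thus installs ketone and phenol without Friedel–Crafts acid near the prenyl groups. The precursor is a fully substituted ortho-silylaryl triflate (C1 SiMe3, C2 OTf, C3/C5 prenyl, C4 OMe, C6 OMOM), built from 5-methoxyresorcinol by three directed lithiations.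

Key step: step 8

Remark: ring A is numbered C1 (aroyl), C2 and C6 (oxygen), C3 and C5 (prenyl = 3-methylbut-2-en-1-yl), C4 (OMe), ring B is the 4-hydroxyphenyl ring, and no numbered compound has a stereocentre or a stereogenic double bond, so the SMILES need no stereodescriptors.

Step 1
Reactants: 1 5-methoxyresorcinol
Product: 2 1-methoxy-3,5-bis(methoxymethoxy)benzene
Conditions: NaH, MOMCl, DMF, 0 °C to rt
Reagents that add atoms: chloromethyl methyl ether (MOMCl), COCCl
Why: Both sodium phenoxides should be alkylated on oxygen by the hard electrophile MOMCl (Williamson ether synthesis), giving a symmetric bis-acetal whose oxygens direct every later lithiation.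

Step 2
Reactants: 2 1-methoxy-3,5-bis(methoxymethoxy)benzene
Product: 4 [4-methoxy-2,6-bis(methoxymethoxy)phenyl]trimethylsilane, via aryllithium 3 (not isolated)
Conditions: n-BuLi, THF, 0 °C; Me3SiCl, 0 °C to rt
Reagents that add atoms: chlorotrimethylsilane, C[Si](C)(C)Cl
Why: Directed ortho-metalation should occur at the hydrogen between the two MOM ethers, the most acidic and doubly coordinated site, and the silyl quench installs the group that first blocks this position and later triggers the aryne.

Step 3
Reactants: 4 [4-methoxy-2,6-bis(methoxymethoxy)phenyl]trimethylsilane; 5 prenyl bromide (1-bromo-3-methylbut-2-ene)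
Product: 8 [4-methoxy-2,6-bis(methoxymethoxy)-3-(3-methylbut-2-en-1-yl)phenyl]trimethylsilane, via aryllithium 6 (not isolated), via arylcopper 7 (not isolated)
Conditions: n-BuLi, TMEDA, THF, 0 °C; CuBr·SMe2, −78 to −40 °C; then 5, −78 °C to rt
Reagents that add atoms: none
Why: Directed ortho-metalation at one of the two equivalent hydrogens flanked by a MOM ether and the methoxy group, transmetalation to the arylcopper and allylic substitution on prenyl bromide should give the linear prenyl arene, because the γ,γ-disubstituted terminus disfavours SN2′ attack.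

Step 4
Reactants: 8 [4-methoxy-2,6-bis(methoxymethoxy)-3-(3-methylbut-2-en-1-yl)phenyl]trimethylsilane; 5 prenyl bromide
Product: 11 [4-methoxy-2,6-bis(methoxymethoxy)-3,5-bis(3-methylbut-2-en-1-yl)phenyl]trimethylsilane, via aryllithium 9 (not isolated), via arylcopper 10 (not isolated)
Conditions: n-BuLi, TMEDA, THF, 0 °C; CuBr·SMe2, −78 to −40 °C; then 5, −78 °C to rt
Reagents that add atoms: none
Why: The same directed ortho-metalation and copper-mediated allylic substitution at the last ring hydrogen should work, because chelation by the flanking MOM and methoxy oxygens makes ring lithiation faster than deprotonation of the benzylic-allylic CH2 of the first prenyl group.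

Step 5
Reactants: 11 [4-methoxy-2,6-bis(methoxymethoxy)-3,5-bis(3-methylbut-2-en-1-yl)phenyl]trimethylsilane
Product: 13 3-methoxy-5-(methoxymethoxy)-2,4-bis(3-methylbut-2-en-1-yl)-6-(trimethylsilyl)phenol, via aryl trimethylsilyl ether 12 (not isolated)
Conditions: Me3SiOTf (1.1 equiv), 2,2′-bipyridyl, MeCN, 0 °C to rt; then aq. NaHCO3, MeOH, rt
Reagents that add atoms: none
Why: Silyl triflate–bipyridyl cleavage of an aryl MOM ether to the aryl silyl ether is buffered and free of protic acid, so the protodesilylation-prone C–Si bond on this electron-rich ring and the prenyl groups should survive, and with about one equivalent of Me3SiOTf the two equivalent acetals should be cleaved statistically to give mainly the mono-phenol after mild hydrolysis, with unreacted 11 recycled.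

Step 6
Reactants: 13 3-methoxy-5-(methoxymethoxy)-2,4-bis(3-methylbut-2-en-1-yl)-6-(trimethylsilyl)phenol
Product: 14 3-methoxy-5-(methoxymethoxy)-2,4-bis(3-methylbut-2-en-1-yl)-6-(trimethylsilyl)phenyl trifluoromethanesulfonate
Conditions: NaH, PhNTf2, THF, 0 °C to rt
Reagents that add atoms: N-phenylbis(trifluoromethanesulfonimide), O=S(=O)(N(c1ccccc1)S(=O)(=O)C(F)(F)F)C(F)(F)F
Why: O-Sulfonylation (triflation) of the sodium phenoxide with PhNTf2 under fluoride-free basic conditions is the standard last step towards ortho-silylaryl triflates and should leave the acetal, the C–Si bond and the alkenes untouched.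

Step 7
Reactants: 15 4-hydroxybenzoic acid
Product: 17 4-(methoxymethoxy)benzoic acid, via methoxymethyl ester 16 (not isolated)
Conditions: NaH, MOMCl, DMF, 0 °C to rt; then LiOH, H2O–MeOH, rt; 1 M HCl to pH 4, 0 °C
Reagents that add atoms: chloromethyl methyl ether (MOMCl), COCCl; lithium hydroxide, [Li+].[OH-]
Why: Exhaustive Williamson-type alkylation of phenoxide and carboxylate followed by saponification of the much more labile methoxymethyl ester should give the acid with its phenol masked, so that only the carboxylate can add to the aryne.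

Step 8
Reactants: 14 3-methoxy-5-(methoxymethoxy)-2,4-bis(3-methylbut-2-en-1-yl)-6-(trimethylsilyl)phenyl trifluoromethanesulfonate; 17 4-(methoxymethoxy)benzoic acid
Product: 19 [2-hydroxy-4-methoxy-6-(methoxymethoxy)-3,5-bis(3-methylbut-2-en-1-yl)phenyl][4-(methoxymethoxy)phenyl]methanone, via aryne 18 (not isolated)
Conditions: 17 (2 equiv), CsF (5 equiv), THF, 125 °C, sealed tube
Reagents that add atoms: none
Why: CsF removes the silyl group from C1 with loss of triflate from C2 and so unmasks aryne 18; the caesium salt of 17 then bonds through a carboxylate oxygen to C2, and the carbanion left on C1 adds to the carbonyl of the aryl ester just formed, passing through a strained four-membered alkoxide whose collapse moves the aroyl group to C1 and frees the C2 oxygen as phenoxide. The closest known reaction type is the insertion of arynes from ortho-silylaryl triflates into the C–O bond of aromatic carboxylic acids with CsF in hot THF, which gives ortho-hydroxyaryl ketones. No ring is retained, since the four-membered ring is only transient, and no stereocentre is formed. The selectivity needed is oxygen at C2 and acyl at C1: the inductively withdrawing MOM-oxy group on C6 distorts the aryne so that the distal carbon C2 is the electrophilic one and the negative charge develops next to oxygen on C1, while each aryne carbon carries one ortho substituent, so that sterics add little bias against this. Excess CsF converts the acid fully into its caesium salt and the high temperature favours the intramolecular acyl shift over protonation of the aryl anion, which would stop at the aryl ester. The MOM ethers, the methyl ether and the prenyl groups should be inert to fluoride and carboxylate under these conditions.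

Step 9
Reactants: 19 [2-hydroxy-4-methoxy-6-(methoxymethoxy)-3,5-bis(3-methylbut-2-en-1-yl)phenyl][4-(methoxymethoxy)phenyl]methanone
Product: 20 vismiaphenone D, [2,6-dihydroxy-4-methoxy-3,5-bis(3-methylbut-2-en-1-yl)phenyl](4-hydroxyphenyl)methanone
Conditions: HCl (1 M in MeOH), 25 °C
Reagents that add atoms: none
Why: Acid-catalysed transacetalisation to methanol (MOM ether cleavage), fastest for the C6 ether next to the carbonyl, should remove both acetals under conditions too mild for protonation of the trisubstituted alkenes and chroman formation with the neighbouring phenols.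

Compound list
1 | 5-methoxyresorcinol | COc1cc(O)cc(O)c1 | starting material
2 | 1-methoxy-3,5-bis(methoxymethoxy)benzene | COCOc1cc(OC)cc(OCOC)c1 | intermediate
3 | [4-methoxy-2,6-bis(methoxymethoxy)phenyl]lithium | [Li]c1c(OCOC)cc(OC)cc1OCOC | intermediate
4 | [4-methoxy-2,6-bis(methoxymethoxy)phenyl]trimethylsilane | COCOc1cc(OC)cc(OCOC)c1[Si](C)(C)C | intermediate
5 | prenyl bromide (1-bromo-3-methylbut-2-ene) | CC(C)=CCBr | starting material
6 | [6-methoxy-2,4-bis(methoxymethoxy)-3-(trimethylsilyl)phenyl]lithium | COCOc1c([Li])c(OC)cc(OCOC)c1[Si](C)(C)C | intermediate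
7 | [6-methoxy-2,4-bis(methoxymethoxy)-3-(trimethylsilyl)phenyl]copper | COCOc1c([Cu])c(OC)cc(OCOC)c1[Si](C)(C)C | intermediate
8 | [4-methoxy-2,6-bis(methoxymethoxy)-3-(3-methylbut-2-en-1-yl)phenyl]trimethylsilane | COCOc1c(CC=C(C)C)c(OC)cc(OCOC)c1[Si](C)(C)C | intermediate
9 | [2-methoxy-4,6-bis(methoxymethoxy)-3-(3-methylbut-2-en-1-yl)-5-(trimethylsilyl)phenyl]lithium | COCOc1c(CC=C(C)C)c(OC)c([Li])c(OCOC)c1[Si](C)(C)C | intermediate
10 | [2-methoxy-4,6-bis(methoxymethoxy)-3-(3-methylbut-2-en-1-yl)-5-(trimethylsilyl)phenyl]copper | COCOc1c(CC=C(C)C)c(OC)c([Cu])c(OCOC)c1[Si](C)(C)C | intermediate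
11 | [4-methoxy-2,6-bis(methoxymethoxy)-3,5-bis(3-methylbut-2-en-1-yl)phenyl]trimethylsilane | COCOc1c(CC=C(C)C)c(OC)c(CC=C(C)C)c(OCOC)c1[Si](C)(C)C | intermediate
12 | [3-methoxy-5-(methoxymethoxy)-2,4-bis(3-methylbut-2-en-1-yl)-6-(trimethylsilyl)phenoxy]trimethylsilane | COCOc1c(CC=C(C)C)c(OC)c(CC=C(C)C)c(O[Si](C)(C)C)c1[Si](C)(C)C | intermediate
13 | 3-methoxy-5-(methoxymethoxy)-2,4-bis(3-methylbut-2-en-1-yl)-6-(trimethylsilyl)phenol | COCOc1c(CC=C(C)C)c(OC)c(CC=C(C)C)c(O)c1[Si](C)(C)C | intermediate
14 | 3-methoxy-5-(methoxymethoxy)-2,4-bis(3-methylbut-2-en-1-yl)-6-(trimethylsilyl)phenyl trifluoromethanesulfonate | COc1c(CC=C(C)C)c(OCOC)c([Si](C)(C)C)c(OS(=O)(=O)C(F)(F)F)c1CC=C(C)C | intermediate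
15 | 4-hydroxybenzoic acid | O=C(O)c1ccc(O)cc1 | starting material
16 | methoxymethyl 4-(methoxymethoxy)benzoate | COCOC(=O)c1ccc(OCOC)cc1 | intermediate
17 | 4-(methoxymethoxy)benzoic acid | COCOc1ccc(C(=O)O)cc1 | intermediate
18 | 1,2-didehydro-4-methoxy-6-(methoxymethoxy)-3,5-bis(3-methylbut-2-en-1-yl)benzene (aryne, ring A numbering) | COC1=C(CC=C(C)C)C#CC(OCOC)=C1CC=C(C)C | intermediate
19 | [2-hydroxy-4-methoxy-6-(methoxymethoxy)-3,5-bis(3-methylbut-2-en-1-yl)phenyl][4-(methoxymethoxy)phenyl]methanone (6,4′-bis-O-MOM vismiaphenone D) | COc1c(CC=C(C)C)c(OCOC)c(C(=O)c2ccc(OCOC)cc2)c(O)c1CC=C(C)C | intermediate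
20 | vismiaphenone D, [2,6-dihydroxy-4-methoxy-3,5-bis(3-methylbut-2-en-1-yl)phenyl](4-hydroxyphenyl)methanone | COc1c(CC=C(C)C)c(O)c(C(=O)c2ccc(O)cc2)c(O)c1CC=C(C)C | target

Total step count: 9. Longest linear sequence: 8 steps (steps 1 to 6, 8 and 9); step 7 makes the acid partner.

Steps most likely to fail

Step 8. Carboxylate attack at the hindered C2 may be slower than consumption of the aryne by ene reaction with the prenyl alkenes of a second molecule, addition may occur at C1 instead, or protonation of the aryl anion may outrun the acyl shift and stop at the aryl ester. In the fallback the aryne is given up and the C1–C(=O) bond is made by aryllithium addition. It sets out from 11. Fluoride-induced protodesilylation (Bu4NF, DMF, 80 °C) should give 2-methoxy-4,6-bis(methoxymethoxy)-1,3-bis(3-methylbut-2-en-1-yl)benzene F1. Directed lithiation between the two MOM ethers (n-BuLi, THF, 0 °C) and addition to commercial 4-(methoxymethoxy)benzaldehyde should give racemic [4-methoxy-2,6-bis(methoxymethoxy)-3,5-bis(3-methylbut-2-en-1-yl)phenyl][4-(methoxymethoxy)phenyl]methanol F2. Oxidation with Dess–Martin periodinane (NaHCO3, CH2Cl2) should give [4-methoxy-2,6-bis(methoxymethoxy)-3,5-bis(3-methylbut-2-en-1-yl)phenyl][4-(methoxymethoxy)phenyl]methanone F3. The conditions of step 9 then remove all three MOM ethers, so the fallback comes back to the route at 20.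

Step 5. The two MOM ethers are equivalent, so cleavage may run on to the diol or stop short, and the C–Si bond may be lost by protodesilylation while the silyl ether is hydrolysed. In the fallback the two oxygens are made different at the outset instead of being told apart late. It sets out from 1. One equivalent each of NaH and MOMCl should give 3-methoxy-5-(methoxymethoxy)phenol F4, separable from 2 and recovered 1. ClC(O)NEt2 and K2CO3 in MeCN should give 3-methoxy-5-(methoxymethoxy)phenyl N,N-diethylcarbamate F5. s-BuLi/TMEDA at −78 °C and Me3SiCl should silylate between the two directing groups to give 5-methoxy-3-(methoxymethoxy)-2-(trimethylsilyl)phenyl N,N-diethylcarbamate F6. Two rounds of lithiation (s-BuLi/TMEDA, −78 °C), CuBr·SMe2 and prenyl bromide 5 should give first 3-methoxy-5-(methoxymethoxy)-2-(3-methylbut-2-en-1-yl)-6-(trimethylsilyl)phenyl N,N-diethylcarbamate F7, the carbamate being the stronger director, and then 3-methoxy-5-(methoxymethoxy)-2,4-bis(3-methylbut-2-en-1-yl)-6-(trimethylsilyl)phenyl N,N-diethylcarbamate F8. LiAlH4 in THF removes the carbamate reductively and leaves the MOM ether, the C–Si bond and the alkenes, so the fallback comes back to the route at 13.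

Step 9. Protonation of a prenyl alkene and capture by the neighbouring phenol (chroman formation) may compete with acetal cleavage, especially while the slower acetal on ring B is still being removed. In the fallback the acetals are exchanged for silyl ethers without protic acid and these are then cleaved by fluoride. It sets out from 19. Et3SiOTf and 2,2′-bipyridyl in MeCN, followed by Et3N to cap the free phenol, should give [4-methoxy-3,5-bis(3-methylbut-2-en-1-yl)-2,6-bis(triethylsilyloxy)phenyl][4-(triethylsilyloxy)phenyl]methanone F9. Bu4NF buffered with AcOH in THF at 0 °C cleaves the three aryl silyl ethers, so the fallback comes back to the route at 20.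

Further compounds
F1 | step 8 | 2-methoxy-4,6-bis(methoxymethoxy)-1,3-bis(3-methylbut-2-en-1-yl)benzene | COCOc1cc(OCOC)c(CC=C(C)C)c(OC)c1CC=C(C)C
F2 | step 8 | racemic [4-methoxy-2,6-bis(methoxymethoxy)-3,5-bis(3-methylbut-2-en-1-yl)phenyl][4-(methoxymethoxy)phenyl]methanol | COCOc1ccc(C(O)c2c(OCOC)c(CC=C(C)C)c(OC)c(CC=C(C)C)c2OCOC)cc1
F3 | step 8 | [4-methoxy-2,6-bis(methoxymethoxy)-3,5-bis(3-methylbut-2-en-1-yl)phenyl][4-(methoxymethoxy)phenyl]methanone | COCOc1ccc(C(=O)c2c(OCOC)c(CC=C(C)C)c(OC)c(CC=C(C)C)c2OCOC)cc1
F4 | step 5 | 3-methoxy-5-(methoxymethoxy)phenol | COCOc1cc(O)cc(OC)c1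
F5 | step 5 | 3-methoxy-5-(methoxymethoxy)phenyl N,N-diethylcarbamate | CCN(CC)C(=O)Oc1cc(OC)cc(OCOC)c1
F6 | step 5 | 5-methoxy-3-(methoxymethoxy)-2-(trimethylsilyl)phenyl N,N-diethylcarbamate | CCN(CC)C(=O)Oc1cc(OC)cc(OCOC)c1[Si](C)(C)C
F7 | step 5 | 3-methoxy-5-(methoxymethoxy)-2-(3-methylbut-2-en-1-yl)-6-(trimethylsilyl)phenyl N,N-diethylcarbamate | CCN(CC)C(=O)Oc1c(CC=C(C)C)c(OC)cc(OCOC)c1[Si](C)(C)C
F8 | step 5 | 3-methoxy-5-(methoxymethoxy)-2,4-bis(3-methylbut-2-en-1-yl)-6-(trimethylsilyl)phenyl N,N-diethylcarbamate | CCN(CC)C(=O)Oc1c(CC=C(C)C)c(OC)c(CC=C(C)C)c(OCOC)c1[Si](C)(C)C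
F9 | step 9 | [4-methoxy-3,5-bis(3-methylbut-2-en-1-yl)-2,6-bis(triethylsilyloxy)phenyl][4-(triethylsilyloxy)phenyl]methanone | CC[Si](CC)(CC)Oc1ccc(C(=O)c2c(O[Si](CC)(CC)CC)c(CC=C(C)C)c(OC)c(CC=C(C)C)c2O[Si](CC)(CC)CC)cc1
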